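**Retrosynthetic overview**

- Numbering used throughout: cyclohexene C1 (methyl-bearing olefinic carbon), C2 (=CH), C3 (stilbene-aryl), C4 (aroyl), C5 (aryl), C6 (CH2). The target is the hepta-MOM ether after global acetal cleavage, and the last C–C bond made is aryl–C3.
- Aryl–C3 is cut into two electrophiles, a C3 allylic acetate of the fully substituted cyclohexene and the 5-bromo-stilbene. They are united by a nickel-catalysed reductive cross-electrophile coupling that sets C3 by relay from C4.
- Enabling feature: C3 is allylic to the C1=C2 olefin and next to the C4 stereocentre, so a C3–O bond ionises to an allyl–nickel unit with a secondary (C3) and a tertiary (C1) terminus and one shielded face. The partner atom is C5 of the 2,4-dioxygenated styryl ring, a position where bromine can be bought in.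
- The cyclohexene is the only ring built (step 5, intermolecular [4+2]). A borate-catalysed enantioselective Diels–Alder of the 2′-hydroxychalcone with (E)-1-acetoxy-3-methylbutadiene sets C4 and C5 and puts the C3 acetate and C1 methyl in place.
- The chalcone comes from a Claisen–Schmidt condensation and the bromo-stilbene from a Heck reaction that is chemoselective for C–I over C–Br; the four arene rings are bought.

Key step: step 10

**Remarks on the chemistry (assumptions)**

- The (R)-configured BINOL borate is assumed to shield the chalcone face that leads to (4R,5S). If the opposite sense applies, the (S)-ligand is used and nothing else changes.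
- Compound 8 is drawn as the endo adduct (acetate cis to aroyl). Any C3 epimer would be carried along, because the C3–O stereocentre is erased in step 10.

**Route**

Step 1
Reactants: 1 2,4-dihydroxyacetophenone
Product: 2 1-[2-hydroxy-4-(methoxymethoxy)phenyl]ethan-1-one
Conditions: MOMCl (1.1 equiv), K2CO3, acetone, 0 °C to rt
Reagents that add atoms: chloromethyl methyl ether (MOMCl), COCCl
Why: Williamson-type O-alkylation (MOM protection); the 2-OH is hydrogen-bonded to the acetyl carbonyl, so mild base and one equivalent of MOMCl should etherify only the 4-OH and keep the chelating phenol needed in steps 3 and 5.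

Step 2
Reactants: 3 2,4-dihydroxybenzaldehyde
Product: 4 2,4-bis(methoxymethoxy)benzaldehyde
Conditions: NaH, MOMCl (2.4 equiv each), DMF, 0 °C to rt
Reagents that add atoms: chloromethyl methyl ether (MOMCl), COCCl
Why: MOM protection (Williamson-type O-alkylation) after full deprotonation with NaH should cap both phenols, including the hydrogen-bonded 2-OH, so that the aldehyde is not deactivated as a phenoxide in the aldol step.

Step 3
Reactants: 2 1-[2-hydroxy-4-(methoxymethoxy)phenyl]ethan-1-one, 4 2,4-bis(methoxymethoxy)benzaldehyde
Product: 5 (E)-3-[2,4-bis(methoxymethoxy)phenyl]-1-[2-hydroxy-4-(methoxymethoxy)phenyl]prop-2-en-1-one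
Conditions: KOH (50% aq.), EtOH, rt; then aq. NH4Cl to neutral pH
Reagents that add atoms: none
Why: Claisen–Schmidt (crossed aldol) condensation; the methyl ketone enolate adds to the non-enolisable aldehyde and E1cB dehydration should give the conjugated E-enone, with the MOM acetals stable to base.

Step 4
Reactants: 6 3-methylbut-2-enal (prenal)
Product: 7 (E)-3-methylbuta-1,3-dien-1-yl acetate
Conditions: isopropenyl acetate (excess), TsOH·H2O (cat.), reflux with slow removal of acetone; fractional distillation
Reagents that add atoms: isopropenyl acetate, CC(=C)OC(C)=O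
Why: Acid-catalysed enol acetylation (transesterification with isopropenyl acetate) traps the γ-deprotonated dienol of the enal as the conjugated dienyl acetate, the E-isomer being favoured and enriched by distillation.

Step 5
Reactants: 5 (E)-3-[2,4-bis(methoxymethoxy)phenyl]-1-[2-hydroxy-4-(methoxymethoxy)phenyl]prop-2-en-1-one, 7 (E)-3-methylbuta-1,3-dien-1-yl acetate
Product: 8 (1S,5S,6R)-5-[2,4-bis(methoxymethoxy)phenyl]-6-[2-hydroxy-4-(methoxymethoxy)benzoyl]-3-methylcyclohex-2-en-1-yl acetate (3S,4R,5S in target numbering; acetate cis to aroyl, aroyl trans to aryl)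
Conditions: B(OPh)3 (20 mol%), (R)-3,3′-dibromo-BINOL (22 mol%), 4 Å MS, PhCF3, 25 to 40 °C; 7 (3 equiv); aqueous work-up
Reagents that add atoms: none
Why: Chiral borate-catalysed enantioselective Diels–Alder reaction of a 2′-hydroxychalcone; phenol and carbonyl chelate boron, which activates the enone and lets the BINOL unit shield one face (sets C4 and C5, trans through the E-alkene), the ortho/para orientation of the 1-acetoxy-3-methyl diene places OAc on C3 and methyl on C1, and endo approach sets C3–OAc cis to the aroyl group.

Step 6
Reactants: 9 5-bromo-2,4-dihydroxybenzaldehyde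
Product: 10 5-bromo-2,4-bis(methoxymethoxy)benzaldehyde
Conditions: NaH, MOMCl (2.4 equiv each), DMF, 0 °C to rt
Reagents that add atoms: chloromethyl methyl ether (MOMCl), COCCl
Why: MOM protection (Williamson-type O-alkylation) of both phenoxides should proceed without touching the aryl bromide or the aldehyde.

Step 7
Reactants: 10 5-bromo-2,4-bis(methoxymethoxy)benzaldehyde
Product: 11 1-bromo-5-ethenyl-2,4-bis(methoxymethoxy)benzene
Conditions: MePPh3Br, KOtBu, THF, 0 °C to rt
Reagents that add atoms: methyltriphenylphosphonium bromide, C[P+](c1ccccc1)(c1ccccc1)c1ccccc1.[Br-]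
Why: Wittig methylenation; the non-stabilised ylide converts the aldehyde into the terminal alkene and should leave aryl bromide and MOM ethers untouched, and no stereocentre is formed.

Step 8
Reactants: 12 5-iodobenzene-1,3-diol (5-iodoresorcinol)
Product: 13 1-iodo-3,5-bis(methoxymethoxy)benzene
Conditions: NaH, MOMCl (2.4 equiv each), DMF, 0 °C to rt
Reagents that add atoms: chloromethyl methyl ether (MOMCl), COCCl
Why: MOM protection (Williamson-type O-alkylation) of both phenols should be clean, as the aryl iodide is inert to these conditions.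

Step 9
Reactants: 11 1-bromo-5-ethenyl-2,4-bis(methoxymethoxy)benzene, 13 1-iodo-3,5-bis(methoxymethoxy)benzene
Product: 14 1-bromo-5-{(E)-2-[3,5-bis(methoxymethoxy)phenyl]ethenyl}-2,4-bis(methoxymethoxy)benzene
Conditions: Pd(OAc)2 (5 mol%), n-Bu4NCl, NaHCO3, DMF, 60 °C
Reagents that add atoms: none
Why: Mizoroki–Heck reaction under ligand-free Jeffery conditions; Pd(0) should insert into the C–I bond of 13 far faster than into the electron-rich C–Br bond of 11, and syn-carbopalladation followed by syn-β-hydride elimination should give the E-stilbene with bromine retained.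

Step 10
Reactants: 8 (1S,5S,6R)-5-[2,4-bis(methoxymethoxy)phenyl]-6-[2-hydroxy-4-(methoxymethoxy)benzoyl]-3-methylcyclohex-2-en-1-yl acetate, 14 1-bromo-5-{(E)-2-[3,5-bis(methoxymethoxy)phenyl]ethenyl}-2,4-bis(methoxymethoxy)benzene
Product: 15 [(1R,2R,6S)-2-{5-[(E)-2-[3,5-bis(methoxymethoxy)phenyl]ethenyl]-2,4-bis(methoxymethoxy)phenyl}-6-[2,4-bis(methoxymethoxy)phenyl]-4-methylcyclohex-3-en-1-yl][2-hydroxy-4-(methoxymethoxy)phenyl]methanone (3R,4R,5S in target numbering; all-trans)
Conditions: NiCl2·glyme (10 mol%), 4,4′-di-tert-butyl-2,2′-bipyridine (12 mol%), Zn dust (2 equiv), DMA/THF, 40 °C, argon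
Reagents that add atoms: none
Why: Nickel(0), regenerated by zinc, ionises the allylic acetate of 8 to a cyclohexenyl allyl–nickel unit spanning C1–C2–C3 and also activates the C–Br bond of 14; C(sp2)–C(sp3) reductive elimination from an aryl–nickel–allyl intermediate forms the aryl–C3 bond, so two electrophiles are joined without a preformed organometallic that would attack the ketone. The closest known reaction type is the nickel-catalysed reductive cross-electrophile allylation of aryl bromides with allylic acetates, including cyclohexenyl acetates; no ring is closed. The new C3 stereocentre is set by substrate control: nickel, and hence the aryl group it delivers, should sit on the allyl face anti to the C4 aroyl group, giving the 3,4-trans (3R) product, and because the C3–O stereocentre is lost in the allyl intermediate both C3 epimers of 8 should converge. Regioselectivity between the allyl termini is needed and is secured by C3 being secondary while C1 is tertiary and methyl-bearing, so bond formation at C1 would have to build a quaternary carbon. Site selectivity on the arene is fixed by the position of bromine, and the base-free medium should spare the β-acetoxy ketone from elimination and leave the MOM ethers, the chelated phenol, the ketone and the stilbene untouched.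

Step 11
Reactants: 15 [(1R,2R,6S)-2-{5-[(E)-2-[3,5-bis(methoxymethoxy)phenyl]ethenyl]-2,4-bis(methoxymethoxy)phenyl}-6-[2,4-bis(methoxymethoxy)phenyl]-4-methylcyclohex-3-en-1-yl][2-hydroxy-4-(methoxymethoxy)phenyl]methanone
Product: 16 [(1R,2R,6S)-6-(2,4-dihydroxyphenyl)-2-{5-[(E)-2-(3,5-dihydroxyphenyl)ethenyl]-2,4-dihydroxyphenyl}-4-methylcyclohex-3-en-1-yl](2,4-dihydroxyphenyl)methanone (the target)
Conditions: 3 M aq. HCl/MeOH/THF, 25 to 40 °C; NaHCO3 quench
Reagents that add atoms: none
Why: Acid-catalysed acetal solvolysis (MOM cleavage); each aryl O–CH2–OMe acetal is protonated and the oxocarbenium ion is captured by methanol as dimethoxymethane, at an acidity and temperature kept low so that the C1=C2 olefin, the stilbene and the three stereocentres (C4 already in the favoured all-trans arrangement) should stay untouched.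

**Compound list**

1 | 2,4-dihydroxyacetophenone | CC(=O)c1ccc(O)cc1O | starting material
2 | 1-[2-hydroxy-4-(methoxymethoxy)phenyl]ethan-1-one | CC(=O)c1ccc(OCOC)cc1O | intermediate
3 | 2,4-dihydroxybenzaldehyde | O=Cc1ccc(O)cc1O | starting material
4 | 2,4-bis(methoxymethoxy)benzaldehyde | O=Cc1ccc(OCOC)cc1OCOC | intermediate
5 | (E)-3-[2,4-bis(methoxymethoxy)phenyl]-1-[2-hydroxy-4-(methoxymethoxy)phenyl]prop-2-en-1-one | O=C(/C=C/c1ccc(OCOC)cc1OCOC)c1ccc(OCOC)cc1O | intermediate
6 | 3-methylbut-2-enal | CC(C)=CC=O | starting material
7 | (E)-3-methylbuta-1,3-dien-1-yl acetate | CC(=O)O/C=C/C(C)=C | intermediate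
8 | (1S,5S,6R)-5-[2,4-bis(methoxymethoxy)phenyl]-6-[2-hydroxy-4-(methoxymethoxy)benzoyl]-3-methylcyclohex-2-en-1-yl acetate | CC1=C[C@H](OC(C)=O)[C@H](C(=O)c2ccc(OCOC)cc2O)[C@@H](c2ccc(OCOC)cc2OCOC)C1 | intermediate
9 | 5-bromo-2,4-dihydroxybenzaldehyde | O=Cc1cc(Br)c(O)cc1O | starting material
10 | 5-bromo-2,4-bis(methoxymethoxy)benzaldehyde | O=Cc1cc(Br)c(OCOC)cc1OCOC | intermediate
11 | 1-bromo-5-ethenyl-2,4-bis(methoxymethoxy)benzene | C=Cc1cc(Br)c(OCOC)cc1OCOC | intermediate
12 | 5-iodobenzene-1,3-diol | Oc1cc(O)cc(I)c1 | starting material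
13 | 1-iodo-3,5-bis(methoxymethoxy)benzene | COCOc1cc(I)cc(OCOC)c1 | intermediate
14 | 1-bromo-5-{(E)-2-[3,5-bis(methoxymethoxy)phenyl]ethenyl}-2,4-bis(methoxymethoxy)benzene | COCOc1cc(OCOC)cc(/C=C/c2cc(Br)c(OCOC)cc2OCOC)c1 | intermediate
15 | [(1R,2R,6S)-2-{5-[(E)-2-[3,5-bis(methoxymethoxy)phenyl]ethenyl]-2,4-bis(methoxymethoxy)phenyl}-6-[2,4-bis(methoxymethoxy)phenyl]-4-methylcyclohex-3-en-1-yl][2-hydroxy-4-(methoxymethoxy)phenyl]methanone | CC1=C[C@@H](c2cc(/C=C/c3cc(OCOC)cc(OCOC)c3)c(OCOC)cc2OCOC)[C@H](C(=O)c2ccc(OCOC)cc2O)[C@@H](c2ccc(OCOC)cc2OCOC)C1 | intermediate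
16 | [(1R,2R,6S)-6-(2,4-dihydroxyphenyl)-2-{5-[(E)-2-(3,5-dihydroxyphenyl)ethenyl]-2,4-dihydroxyphenyl}-4-methylcyclohex-3-en-1-yl](2,4-dihydroxyphenyl)methanone | CC1=C[C@@H](c2cc(/C=C/c3cc(O)cc(O)c3)c(O)cc2O)[C@H](C(=O)c2ccc(O)cc2O)[C@@H](c2ccc(O)cc2O)C1 | target

**Step count and risks**

Total step count: 11. Longest linear sequence: 5 steps (1 → 3 → 5 → 10 → 11, or equally 6 → 7 → 9 → 10 → 11).

The three steps most likely to fail:

Step 10 (key coupling). What may go wrong: loss of acetic acid across C3–C4 to the conjugated dienone, homocoupling or simple reduction of either electrophile, protonolysis of the aryl–nickel species by the free chelated phenol, or bond formation on the allyl face syn to the aroyl group. The fallback keeps the same bond but changes to a two-electron, stereospecific nucleophile–electrophile coupling. It sets out from 14: Miyaura borylation (B2pin2, Pd(dppf)Cl2, KOAc, dioxane, 80 °C) should give the aryl pinacol boronate 2-[5-{(E)-2-[3,5-bis(methoxymethoxy)phenyl]ethenyl}-2,4-bis(methoxymethoxy)phenyl]-4,4,5,5-tetramethyl-1,3,2-dioxaborolane F1. A palladium(0)-catalysed Suzuki–Miyaura-type allylic arylation of 8 with this boronate (Pd2(dba)3, PPh3, KF, THF/H2O, 40 °C) then comes back to the route at 15. Oxidative addition anti to the acetate, which is cis to the aroyl group in 8, followed by aryl transfer from palladium with retention should give the same 3,4-trans product.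

Step 5 (asymmetric Diels–Alder). What may go wrong: slow cycloaddition or weak enantioface discrimination by the chiral borate with an oxygenated diene, and loss of acetic acid from the boron-bound adduct. The fallback replaces asymmetric catalysis by resolution. It sets out from 5 and 7: stoichiometric achiral promotion (B(OPh)3, toluene, 60 °C, or heat alone) should give the racemic adduct, that is 8 together with its mirror image (1R,5R,6S)-5-[2,4-bis(methoxymethoxy)phenyl]-6-[2-hydroxy-4-(methoxymethoxy)benzoyl]-3-methylcyclohex-2-en-1-yl acetate F2. Preparative chromatography on a chiral stationary phase separates the two, and the route is rejoined at 8.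

Step 11 (global deprotection). What may go wrong: acid-mediated addition of the phenol ortho to C3 onto the C1=C2 olefin (chroman formation), acid-induced oligomerisation of the electron-rich stilbene, or incomplete cleavage of seven acetals. The fallback unveils the phenols without protic acid through silyl ethers. It sets out from 15: TMSOTf/2,2′-bipyridyl (CH2Cl2, 0 °C to rt) should convert every aryl MOM ether into the aryl trimethylsilyl ether and silylate the chelated phenol as well, giving the octakis(trimethylsilyl) ether of the target F3. Catalytic K2CO3 in MeOH at 0 °C under argon then frees the phenols and comes back to the route at 16.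

Further compounds
F1 | step 10 | 2-[5-{(E)-2-[3,5-bis(methoxymethoxy)phenyl]ethenyl}-2,4-bis(methoxymethoxy)phenyl]-4,4,5,5-tetramethyl-1,3,2-dioxaborolane | CC1(C)OB(OC1(C)C)c1cc(/C=C/c2cc(OCOC)cc(OCOC)c2)c(OCOC)cc1OCOC
F2 | step 5 | (1R,5R,6S)-5-[2,4-bis(methoxymethoxy)phenyl]-6-[2-hydroxy-4-(methoxymethoxy)benzoyl]-3-methylcyclohex-2-en-1-yl acetate (enantiomer of 8) | CC1=C[C@@H](OC(C)=O)[C@@H](C(=O)c2ccc(OCOC)cc2O)[C@H](c2ccc(OCOC)cc2OCOC)C1
F3 | step 11 | octakis(trimethylsilyl) ether of the target, [(1R,2R,6S)-2-{5-[(E)-2-[3,5-bis(trimethylsilyloxy)phenyl]ethenyl]-2,4-bis(trimethylsilyloxy)phenyl}-6-[2,4-bis(trimethylsilyloxy)phenyl]-4-methylcyclohex-3-en-1-yl][2,4-bis(trimethylsilyloxy)phenyl]methanone | CC1=C[C@@H](c2cc(/C=C/c3cc(O[Si](C)(C)C)cc(O[Si](C)(C)C)c3)c(O[Si](C)(C)C)cc2O[Si](C)(C)C)[C@H](C(=O)c2ccc(O[Si](C)(C)C)cc2O[Si](C)(C)C)[C@@H](c2ccc(O[Si](C)(C)C)cc2O[Si](C)(C)C)C1
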